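The data were generated by integration with constants of no real substance; noise was put on by code.

How much of the electrophile has reacted after 1.0 h in eta, beta and epsilon, and does more nucleophile raise it?

| setting | south | east | eta | beta | epsilon |
|---|---|---|---|---|---|
| electrophile | 0.050 M (fed, over 3.0 min) | 0.050 M (fed, over 3.0 min) | 0.050 M (fed, over 3.0 min) | 0.050 M (fed, over 3.0 min) | 0.050 M (fed, over 3.0 min) |
| nucleophile | 0.036 M | 0.060 M | 0.0500 M | 0.0650 M | 0.0850 M |
| solid base | 0.055 M | 0.055 M | 0.0550 M | 0.0550 M | 0.0550 M |
| protic impurity | 0.010 M | 0.010 M | 0.0100 M | 0.0100 M | 0.0100 M |
| remark | run made earlier | run made earlier |  |  |  |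
| time |  |  | 1.0 h | 1.0 h | 1.0 h |

- south (time / min: electrophile / %, target / %): 12.0: 72, 6; 25.0: 65, 16; 40.0: 61, 22; 50.0: 58, 26; 60.0: 49, 29
- east (time / min: electrophile / %, target / %): 5.00: 76, 3; 10.0: 70, 12; 15.0: 68, 15; 30.0: 54, 26; 60.0: 38, 42

(scatter of a reading: 1.5 percentage points)

* part of the electrophile that has reacted at the end, eta
* part of the electrophile that has reacted at the end, beta
* part of the electrophile that has reacted at the end, epsilon
* what raising the concentration of nucleophile from its lowest to its highest value here does to the part of the electrophile that has reacted (changes below 5 percentage points count as none) (it rises / no change / it falls)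

- given per volume of solution although it is solid: solid base
- at the start none of the solid base is in solution

1. I write the balance of the electrophile, the limiting reagent in beta and epsilon, where it is charged at 0.050 M against 0.0650 M and 0.0850 M of nucleophile. As fractions of the charge, a is what is left, p is target and s is what went elsewhere, so a + p + s = 1, and the part reacted is X = p + s.

2. The readings give s directly. In the east run the feed has ended by 5.00 min, and s is then 21.0%; at 60.0 min it is 20.0%. It appears early and stays.

3. Suppose the protic impurity takes electrophile one to one. Then s = [protic impurity]/[electrophile charge] = 20.0%, the quench share. This comes from the charges, not the readings, and it matches them. The three new flasks carry the same two charges, so they share this s.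

4. Target forms by a bimolecular step, so p at a given time grows with nucleophile. Between the last readings, at the asked time, p climbs 5.42 /M. Taking that line straight, and beyond the east run for epsilon, I reckon X as 56.6%, 64.7% and 75.5%. That is a rise of 19 percentage points.

5. The forecast gives 57% (53% to 61%), 65% (59% to 69%) and 73% (62% to 78%), and for the trend it rises: “The fraction reacted rises with nucleophile.” My epsilon figure stands above its value.

6. The flasks give 56.7%, 63.8% and 71.3%: it rises, by 15 points.

    electrophile + nucleophile → acid set free + target (k = 0.00450 /M/s)
    nucleophile + acid set free ⇌ protonated nucleophile, settled at all times (K = 690 /M)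
    acid set free + free base ⇌ salt of the base, settled at all times (K = 8.10 × 10⁵ /M)
    solid base ⇌ free base, rate k4*(cs4 - [free base]) while solid is left; crystals form when [free base] > cs4 (solubility = 32.0 mM, k = 2.00 × 10⁻⁴ /s)
    acid set free + target → side product (k = 0.0110 /M/s)
    electrophile + protic impurity → quenched substrate (k = 0.800 /M/s)

Eta's 56.7% splits as the balance says: quenched substrate 20.0%, which is s, and target 36.7%, with the protic impurity down to 0% of its charge. A neighbour of beta with 0.013 M of electrophile, other charges held, has a reckoned quench share s = 76.9%. After 1.00 h it holds quenched substrate 76.7%, target 16.6% and electrophile 6.66%, with 93.3% reacted.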